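Feature: in the 3,7-dioxabicyclo[3.3.0]octane core, ring A (C1–C2–O3–C4–C5) carries no substituent on the O3–C4H2 unit. That unit lies between benzylic C2 (aryl A, 3-hydroxy-4,5-dimethoxyphenyl) and ring-fusion carbon C5, so it is one molecule of formaldehyde held between a cation-stabilising and an anion-stabilising carbon.
End game, read backwards: the phenol comes from its benzyl ether, the C6–aryl B bond (3,4,5-trimethoxyphenyl) from an arylzinc and the C6 oxocarbenium ion of ring B, C6 from a lactone carbonyl, and C5–H from C5–CO2Me.
Key disconnection: C2–O3 and C4–C5 are cut together. This returns formaldehyde and a cyclopropane C1–C2–C5 with aryl A endo, fused to the ring B lactone (C5–C6(=O)–O7–C8–C1) and activated by the ester on C5.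
The cyclopropane lactone comes from a cis-2-aryl-3-(silyloxymethyl)cyclopropane-1,1-diester by desilylation and lactonisation. The diester comes from enantioselective copper-catalysed malonate-carbene transfer to the Z-cinnamyl silyl ether (Still–Gennari olefination, reduction, silylation).
Order of ring formation: cyclopropane, then ring B as lactone, then ring A in the key step at the expense of the cyclopropane. Ring B is kept and only re-functionalised at C6.

Key step: step 8

Numbering remark: C1–C8 are the atoms of the 3,7-dioxabicyclo[3.3.0]octane core of the target (C1 and C5 ring fusion, C2 bears aryl A, C6 bears aryl B). The same labels are kept for these atoms in all intermediates.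
Assumption: the sense of induction of the copper catalyst on this Z-alkene cannot be assigned with certainty, so the ligand antipode that gives the (2R,3R)-cyclopropane is fixed by a trial run; both antipodes derive from commercial phenylglycinol.

Step 1
Reactants: 1 3-hydroxy-4,5-dimethoxybenzaldehyde
Product: 2 3-(benzyloxy)-4,5-dimethoxybenzaldehyde
Conditions: BnBr, K2CO3, DMF, rt
Reagents that add atoms: benzyl bromide, BrCc1ccccc1
Why: Williamson ether synthesis on the only acidic OH gives a benzyl ether that withstands the later bases, hydrides, Lewis acids and organometals and is removed by hydrogenolysis at the end.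

Step 2
Reactants: 2 3-(benzyloxy)-4,5-dimethoxybenzaldehyde; 3 methyl 2-[bis(2,2,2-trifluoroethoxy)phosphoryl]acetate
Product: 4 methyl (Z)-3-[3-(benzyloxy)-4,5-dimethoxyphenyl]prop-2-enoate
Conditions: KN(SiMe3)2, 18-crown-6, THF, −78 °C
Reagents that add atoms: none
Why: In the Still–Gennari olefination the electron-poor phosphonate and the dissociated potassium ion make collapse of the first-formed adduct faster than its equilibration, so an aromatic aldehyde should give the Z-enoate whose geometry later becomes the endo position of aryl A.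

Step 3
Reactants: 4 methyl (Z)-3-[3-(benzyloxy)-4,5-dimethoxyphenyl]prop-2-enoate
Product: 5 (Z)-3-[3-(benzyloxy)-4,5-dimethoxyphenyl]prop-2-en-1-ol
Conditions: iBu2AlH (2.5 equiv), CH2Cl2, −78 °C; aq. potassium sodium tartrate
Reagents that add atoms: none
Why: 1,2-reduction of the enoate by iBu2AlH at low temperature with a neutral work-up leaves the Z double bond untouched and turns the ester carbon into C8 bearing O7.

Step 4
Reactants: 5 (Z)-3-[3-(benzyloxy)-4,5-dimethoxyphenyl]prop-2-en-1-ol
Product: 6 tert-butyl{[(Z)-3-[3-(benzyloxy)-4,5-dimethoxyphenyl]prop-2-en-1-yl]oxy}dimethylsilane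
Conditions: TBSCl, imidazole, CH2Cl2, rt
Reagents that add atoms: tert-butyldimethylsilyl chloride, CC(C)(C)[Si](C)(C)Cl
Why: Standard silylation removes the O–H bond that a copper carbene would insert into, and the bulky, weakly basic silyl ether oxygen is a poor partner for oxonium ylide formation.

Step 5
Reactants: 7 dimethyl malonate
Product: 8 dimethyl 2-(phenyl-λ3-iodanylidene)propanedioate (phenyliodonium malonate ylide)
Conditions: PhI(OAc)2, KOH, MeCN, 0 °C
Reagents that add atoms: (diacetoxyiodo)benzene, CC(=O)OI(OC(C)=O)c1ccccc1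
Why: Base-mediated condensation of an active methylene compound with PhI(OAc)2 is the standard preparation of this stabilised iodonium ylide, a diazo-free malonate-carbene source that reacts with copper below room temperature.

Step 6
Reactants: 6 Z-cinnamyl silyl ether; 8 phenyliodonium malonate ylide
Product: 9 dimethyl (2R,3R)-2-[3-(benzyloxy)-4,5-dimethoxyphenyl]-3-{[(tert-butyldimethylsilyl)oxy]methyl}cyclopropane-1,1-dicarboxylate (aryl and CH2OSi cis)
Conditions: 8 (1.5 equiv), Cu(MeCN)4PF6 (10 mol %), 2,2'-[1,3-bis(4-tert-butylphenyl)propane-2,2-diyl]bis(4-phenyl-4,5-dihydro-1,3-oxazole) (one antipode, 12 mol %), 4 Å MS, toluene, 0 °C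
Reagents that add atoms: none
Why: Copper-carbene cyclopropanation with a stabilised iodonium ylide uses a catalyst system (monovalent copper with a side-arm bisoxazoline) established for malonate-carbene transfer to cis-1,2-disubstituted styrenes: the concerted syn addition carries the Z geometry into the cis relation of aryl A on C2 and C8H2 on C1, the chiral pocket chooses the alkene face and thereby sets C1 and C2 together (both R), and the intermolecular mode is chosen because ring closure of an allyl diazomalonate to a five-membered lactone is a weak case for enantiocontrol.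

Step 7
Reactants: 9 cis-cyclopropane diester silyl ether
Product: 11 methyl (1S,5R,6R)-6-[3-(benzyloxy)-4,5-dimethoxyphenyl]-2-oxo-3-oxabicyclo[3.1.0]hexane-1-carboxylate (aryl endo), via hydroxymethyl diester 10 (not isolated)
Conditions: Bu4NF (1.1 equiv), THF, 0 °C to rt
Reagents that add atoms: none
Why: Fluoride desilylation frees the C8 oxygen of 10 next to the one ester that is cis to it on the rigid three-membered ring, and 5-exo-trig lactonisation follows, so that C5 becomes a defined quaternary stereocentre (S) with the lactone ring on the same face as aryl A.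

Step 8
Reactants: 11 endo-aryl cyclopropane lactone ester; 12 formaldehyde (supplied as dried paraformaldehyde)
Product: 14 methyl (1R,2S,5R)-2-[3-(benzyloxy)-4,5-dimethoxyphenyl]-6-oxo-3,7-dioxabicyclo[3.3.0]octane-5-carboxylate (aryl A exo), via oxocarbenium enolate 13 (not isolated)
Conditions: paraformaldehyde (5 equiv CH2O), Sn(OTf)2 (10 mol %), CH2Cl2, rt
Reagents that add atoms: none
Why: The divalent tin triflate binds the lactone and ester carbonyls on C5 as a chelate and polarises the C2–C5 bond; the oxygen of formaldehyde then displaces the C5 enolate from the rear of benzylic C2 (SN2-like, C2–O3 formed) to give 13, and after rotation about C1–C2 the enolate carbon adds to the oxocarbenium carbon (C4–C5 formed). The closest known reaction is the Lewis-acid-catalysed (3+2) cycloaddition of 2-arylcyclopropane-1,1-dicarboxylates with aldehydes, shown also for 3-substituted rings with alkoxyphenyl donors and stereospecific with inversion at the donor carbon; formaldehyde as partner and the lactone fusion are the new features of this application. Ring A closes in a 5-(enolexo)-endo-trig aldol-type step with the O3=C4 bond inside the forming ring, the mode common to all these cycloadditions and accessible to oxocarbenium ions. C2 (S, aryl A exo) follows from inversion of the endo-aryl centre of 11, C5 (R, quaternary) follows from the short tether C1–C2–O3, which lets C4 reach only the enolate face that C2 has just left (a trans-fused bicyclo[3.3.0] system being out of reach), and C1 is not touched. The step needs cleavage of C2–C5 rather than C1–C5, which is secured by the aryl donor on C2 and by the better overlap of the external cyclopropane bond with the lactone carbonyl. It also needs capture by formaldehyde before free ionisation, which is served by relief of the endo-aryl strain, a low catalyst loading and an excess of slowly depolymerising paraformaldehyde.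

Step 9
Reactants: 14 furofuranone ester
Product: 15 (1R,2S,5R)-2-[3-(benzyloxy)-4,5-dimethoxyphenyl]-3,7-dioxabicyclo[3.3.0]octan-6-one
Conditions: LiCl (3 equiv), H2O (3 equiv), DMSO, 150 °C
Reagents that add atoms: none
Why: In the Krapcho demethoxycarbonylation chloride removes the ester methyl group by SN2, CO2 leaves and the lactone enolate is protonated at C5 on the only face that keeps the bicycle cis-fused (C5 R), while ring A should not unzip by β-elimination because the C4–O3 bond lies close to the nodal plane of that enolate.

Step 10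
Reactants: 15 furofuranone
Product: 16 (1R,2S,5R)-2-[3-(benzyloxy)-4,5-dimethoxyphenyl]-3,7-dioxabicyclo[3.3.0]octan-6-ol (lactol, both C6 epimers)
Conditions: iBu2AlH (1.1 equiv), CH2Cl2, −78 °C; aq. potassium sodium tartrate
Reagents that add atoms: none
Why: Partial reduction of a γ-lactone with one equivalent of iBu2AlH at −78 °C stops at the stable aluminium hemiacetal, and the configuration of the lactol carbon is irrelevant because C6 becomes planar again in step 13.

Step 11
Reactants: 16 lactol
Product: 17 (1R,2S,5R)-6-(benzenesulfonyl)-2-[3-(benzyloxy)-4,5-dimethoxyphenyl]-3,7-dioxabicyclo[3.3.0]octane (C6 epimers)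
Conditions: PhSO2H (1.5 equiv), CaCl2, CH2Cl2, rt
Reagents that add atoms: benzenesulfinic acid, O=S(O)c1ccccc1
Why: Lactols exchange the anomeric hydroxyl group for benzenesulfinate under the mild acidity of the reagent itself (formation of a 2-benzenesulfonyl cyclic ether), which gives a storable leaving group at C6 that ionises with zinc or magnesium halides and so avoids a strong Lewis acid such as BF3·OEt2 that could open the benzylic C2–O3 bond and scramble C2.

Step 12
Reactants: 18 5-bromo-1,2,3-trimethoxybenzene
Product: 20 (3,4,5-trimethoxyphenyl)zinc bromide (THF solution used directly), via arylmagnesium bromide 19 (not isolated)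
Conditions: Mg, THF, reflux; then ZnBr2, THF, 0 °C to rt
Reagents that add atoms: magnesium, [Mg]; zinc bromide, Br[Zn]Br
Why: Grignard formation and transmetalation with ZnBr2 give a soft aryl donor that tolerates the acetal-type electrophile of the next step, and the MgBr2 formed alongside serves there as a mild Lewis acid.

Step 13
Reactants: 17 anomeric sulfone; 20 (3,4,5-trimethoxyphenyl)zinc bromide
Product: 22 (1R,2S,5R,6S)-2-[3-(benzyloxy)-4,5-dimethoxyphenyl]-6-(3,4,5-trimethoxyphenyl)-3,7-dioxabicyclo[3.3.0]octane, via bicyclic oxocarbenium ion 21 (not isolated)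
Conditions: 20 (2.5 equiv, solution from step 12), THF, rt
Reagents that add atoms: none
Why: In this substitution of a 2-benzenesulfonyl cyclic ether by an organozinc reagent the zinc and magnesium bromides ionise 17 to 21 and the aryl group is delivered to the convex face of the cis-fused bicycle, away from ring A, which sets C6 as S with aryl B exo while the weakly acidic medium leaves C2 untouched.

Step 14
Reactants: 22 benzyl-protected furofuran
Product: 23 (1R,2S,5R,6S)-2-(3-hydroxy-4,5-dimethoxyphenyl)-6-(3,4,5-trimethoxyphenyl)-3,7-dioxabicyclo[3.3.0]octane (CNP0181235.1)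
Conditions: H2 (1 atm), Pd/C (10 wt %), EtOAc, rt, stopped at consumption of 22
Reagents that add atoms: none
Why: Catalytic hydrogenolysis cleaves the unhindered O–CH2Ph bond of the aryl benzyl ether much faster than the two secondary benzylic C–O bonds inside the bicycle under neutral conditions at one atmosphere, so all four stereocentres and both rings should stay intact.

Compound list
1 | 3-hydroxy-4,5-dimethoxybenzaldehyde | COc1cc(C=O)cc(O)c1OC | starting material
2 | 3-(benzyloxy)-4,5-dimethoxybenzaldehyde | COc1cc(C=O)cc(OCc2ccccc2)c1OC | intermediate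
3 | methyl 2-[bis(2,2,2-trifluoroethoxy)phosphoryl]acetate | COC(=O)CP(=O)(OCC(F)(F)F)OCC(F)(F)F | starting material
4 | methyl (Z)-3-[3-(benzyloxy)-4,5-dimethoxyphenyl]prop-2-enoate | COC(=O)/C=C\c1cc(OC)c(OC)c(OCc2ccccc2)c1 | intermediate
5 | (Z)-3-[3-(benzyloxy)-4,5-dimethoxyphenyl]prop-2-en-1-ol | OC/C=C\c1cc(OC)c(OC)c(OCc2ccccc2)c1 | intermediate
6 | tert-butyldimethylsilyl ether of 5 | CC(C)(C)[Si](C)(C)OC/C=C\c1cc(OC)c(OC)c(OCc2ccccc2)c1 | intermediate
7 | dimethyl malonate | COC(=O)CC(=O)OC | starting material
8 | dimethyl 2-(phenyl-λ3-iodanylidene)propanedioate | COC(=O)[C-](C(=O)OC)[I+]c1ccccc1 | intermediate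
9 | dimethyl (2R,3R)-2-[3-(benzyloxy)-4,5-dimethoxyphenyl]-3-{[(tert-butyldimethylsilyl)oxy]methyl}cyclopropane-1,1-dicarboxylate | CC(C)(C)[Si](C)(C)OC[C@H]1C(C(=O)OC)(C(=O)OC)[C@H]1c1cc(OC)c(OC)c(OCc2ccccc2)c1 | intermediate
10 | dimethyl (2R,3R)-2-[3-(benzyloxy)-4,5-dimethoxyphenyl]-3-(hydroxymethyl)cyclopropane-1,1-dicarboxylate | OC[C@H]1C(C(=O)OC)(C(=O)OC)[C@H]1c1cc(OC)c(OC)c(OCc2ccccc2)c1 | intermediate
11 | methyl (1S,5R,6R)-6-[3-(benzyloxy)-4,5-dimethoxyphenyl]-2-oxo-3-oxabicyclo[3.1.0]hexane-1-carboxylate (aryl endo) | O=C1OC[C@H]2[C@]1(C(=O)OC)[C@H]2c1cc(OC)c(OC)c(OCc2ccccc2)c1 | intermediate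
12 | formaldehyde (as paraformaldehyde) | C=O | starting material
13 | ring-opened oxocarbenium enolate (tin-bound zwitterion; O3=C4 on C2, enolate at C5) | C=[O+][C@@H]([C@H]1COC(=O)C1=C([O-])OC)c1cc(OC)c(OC)c(OCc2ccccc2)c1 | intermediate
14 | methyl (1R,2S,5R)-2-[3-(benzyloxy)-4,5-dimethoxyphenyl]-6-oxo-3,7-dioxabicyclo[3.3.0]octane-5-carboxylate | O=C1OC[C@H]2[C@]1(C(=O)OC)CO[C@@H]2c1cc(OC)c(OC)c(OCc2ccccc2)c1 | intermediate
15 | (1R,2S,5R)-2-[3-(benzyloxy)-4,5-dimethoxyphenyl]-3,7-dioxabicyclo[3.3.0]octan-6-one | O=C1OC[C@H]2[C@@H]1CO[C@@H]2c1cc(OC)c(OC)c(OCc2ccccc2)c1 | intermediate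
16 | (1R,2S,5R)-2-[3-(benzyloxy)-4,5-dimethoxyphenyl]-3,7-dioxabicyclo[3.3.0]octan-6-ol (C6 epimers) | OC1OC[C@H]2[C@@H]1CO[C@@H]2c1cc(OC)c(OC)c(OCc2ccccc2)c1 | intermediate
17 | (1R,2S,5R)-6-(benzenesulfonyl)-2-[3-(benzyloxy)-4,5-dimethoxyphenyl]-3,7-dioxabicyclo[3.3.0]octane (C6 epimers) | O=S(=O)(c1ccccc1)C1OC[C@H]2[C@@H]1CO[C@@H]2c1cc(OC)c(OC)c(OCc2ccccc2)c1 | intermediate
18 | 5-bromo-1,2,3-trimethoxybenzene | COc1cc(Br)cc(OC)c1OC | starting material
19 | (3,4,5-trimethoxyphenyl)magnesium bromide | COc1cc([Mg]Br)cc(OC)c1OC | intermediate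
20 | (3,4,5-trimethoxyphenyl)zinc bromide | COc1cc([Zn]Br)cc(OC)c1OC | intermediate
21 | bicyclic C6=O7 oxocarbenium ion | C1=[O+]C[C@H]2[C@@H]1CO[C@@H]2c1cc(OC)c(OC)c(OCc2ccccc2)c1 | intermediate
22 | (1R,2S,5R,6S)-2-[3-(benzyloxy)-4,5-dimethoxyphenyl]-6-(3,4,5-trimethoxyphenyl)-3,7-dioxabicyclo[3.3.0]octane | COc1cc([C@H]2OC[C@H]3[C@@H]2CO[C@@H]3c2cc(OC)c(OC)c(OC)c2)cc(OCc2ccccc2)c1OC | intermediate
23 | (1R,2S,5R,6S)-2-(3-hydroxy-4,5-dimethoxyphenyl)-6-(3,4,5-trimethoxyphenyl)-3,7-dioxabicyclo[3.3.0]octane | COc1cc([C@H]2OC[C@H]3[C@@H]2CO[C@@H]3c2cc(OC)c(OC)c(OC)c2)cc(O)c1OC | target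

Total step count: 14. Longest linear sequence: 12 (steps 1–4, 6–11, 13, 14).

Steps most likely to fail

1. Step 8.
- What may go wrong: formaldehyde may oligomerise or hydroxymethylate the electron-rich ring faster than it opens the cyclopropane. Heterolysis of C2–C5 ahead of capture may also erode the inversion at C2.
- Fallback: C4 is brought in with a more nucleophilic aldehyde of the proven class and the extra carbons are trimmed afterwards. Setting out from 11, (E)-cinnamaldehyde with Sn(OTf)2 (10 mol %) in CH2Cl2 should give the 4-exo-styryl cycloadduct F1, with the styryl group cis to aryl A across O3. Lemieux–Johnson cleavage (catalytic OsO4, NaIO4, 2,6-lutidine, dioxane–water) gives the 4-exo-formyl furofuranone ester F2. Tsuji–Wilkinson decarbonylation with RhCl(PPh3)3 (1 equiv, toluene, reflux) replaces CHO by H, erases the extra stereocentre and comes back to the route at 14.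

2. Step 6.
- What may go wrong: carbene transfer to the hindered Z-alkene may be slow, facial selectivity may be poor, and a stepwise addition to the electron-rich styrene may leak alkene geometry.
- Fallback: the carbene is tethered to the allylic oxygen, so that cyclopropane and lactone close in one intramolecular event. Setting out from 5, acylation with methyl 3-chloro-3-oxopropanoate (Et3N, CH2Cl2, 0 °C) gives the Z-cinnamyl methyl malonate F3. Diazo transfer with 4-acetamidobenzenesulfonyl azide and Et3N in MeCN gives the diazomalonate F4. Slow addition of F4 to dirhodium tetrakis(methyl 2-oxoazetidine-4-carboxylate), Rh2(MEAZ)4 (the enantiomer that gives 11), in refluxing CH2Cl2 closes both rings stereospecifically. The enantiomeric purity is then raised by recrystallisation. The sequence bypasses steps 4–7 and comes back to the route at 11.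

3. Step 13.
- What may go wrong: ionisation of the sulfone may be slow, the arylzinc may be protonated, or part of the aryl transfer may go to the concave face.
- Fallback: the C6–aryl bond is made by carbonyl addition and ring B is re-closed through the benzylic cation. Setting out from 16, excess Grignard reagent 19 (THF, 0 °C) adds to the open hydroxy-aldehyde form and gives the benzylic/primary diol F5 as carbinol epimers. Catalytic camphorsulfonic acid in CH2Cl2 at 0 °C ionises the 3,4,5-trimethoxybenzylic alcohol, and the C8 hydroxyl group captures the cation with aryl B taking the exo position. The sequence comes back to the route at 22.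

Further compounds
F1 | step 8 | methyl (1R,2S,4S,5R)-2-[3-(benzyloxy)-4,5-dimethoxyphenyl]-6-oxo-4-[(E)-2-phenylethenyl]-3,7-dioxabicyclo[3.3.0]octane-5-carboxylate | O=C1OC[C@H]2[C@]1(C(=O)OC)[C@H](/C=C/c1ccccc1)O[C@@H]2c1cc(OC)c(OC)c(OCc2ccccc2)c1
F2 | step 8 | methyl (1R,2S,4R,5R)-2-[3-(benzyloxy)-4,5-dimethoxyphenyl]-4-formyl-6-oxo-3,7-dioxabicyclo[3.3.0]octane-5-carboxylate | O=C1OC[C@H]2[C@]1(C(=O)OC)[C@H](C=O)O[C@@H]2c1cc(OC)c(OC)c(OCc2ccccc2)c1
F3 | step 6 | (Z)-3-[3-(benzyloxy)-4,5-dimethoxyphenyl]prop-2-en-1-yl methyl propanedioate | COC(=O)CC(=O)OC/C=C\c1cc(OC)c(OC)c(OCc2ccccc2)c1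
F4 | step 6 | (Z)-3-[3-(benzyloxy)-4,5-dimethoxyphenyl]prop-2-en-1-yl methyl 2-diazopropanedioate | COC(=O)C(=[N+]=[N-])C(=O)OC/C=C\c1cc(OC)c(OC)c(OCc2ccccc2)c1
F5 | step 13 | [(2S,3R,4R)-2-[3-(benzyloxy)-4,5-dimethoxyphenyl]-3-(hydroxymethyl)oxolan-4-yl](3,4,5-trimethoxyphenyl)methanol (carbinol epimers) | OC[C@H]1[C@@H](C(O)c2cc(OC)c(OC)c(OC)c2)CO[C@@H]1c1cc(OC)c(OC)c(OCc2ccccc2)c1
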